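## The problem

The target is the salicylic ester of a trans-fused hydroazulene diol of the daucane type. A cycloheptene, numbered C1(Me)=C2–C3–C4–C8–C9–C10, shares the C4–C8 bond with a cyclopentane, C4–C5–C6–C7–C8; C4 bears the angular methyl C14, C7 a tertiary hydroxyl and an isopropyl group, C9 the ester oxygen. Four contiguous stereocentres must be set in one absolute sense: C14 and the C7 hydroxyl lie on one face (β below), the C8 hydrogen, the isopropyl group and the C9 oxygen on the other (α). They can be linked in a chain of control: a temporary, reagent-made centre at C9 can bias addition at C7; the C7 hydroxyl can deliver a carbon to C4; C8 must end trans to C14, which is the thermodynamic but not the kinetic outcome beside the isopropyl group; and C9 can finally be reset from the C7 hydroxyl by internal hydride delivery. Fragile points are the tertiary alcohol (allylic, later cyclopropylcarbinyl, so acid-sensitive), every stage with a C9 ketone, and the salicylate with its free phenol, which belongs at the very end. A C9 ketone makes a β-hydroxy ketone open to retro-aldol cleavage and has C1=C2 in the β,γ position, ready to move into conjugation; the first seven-membered dienone can also lose HBr to a tropone. The feature that opens the route is that C14 is cis to the C7 hydroxyl across C8: a C4=C8 olefin is allylic to the C7 carbinol, so a hydroxyl-bound carbenoid can place a methylene on C4 from the correct face. The extra C14–C8 bond then lies α to C9, where a ketone can break it.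

## Retrosynthesis

The C9–O acyl bond of 29 is cut first, giving diol 26 and acid chloride 27. A phenolic benzoate would not survive the organometallic and dissolving-metal steps, and carrying a protected aryl ester through them only adds steps. In 26 a secondary and a tertiary hydroxyl differ enough for selective acylation. The forward reaction must acylate a hindered secondary alcohol and then free the phenol (via 28) without touching the new ester.

In 26 the C9–H bond is disconnected, leading to ketone 24. A C9 ketone is needed anyway, because it labilizes the C8–C14 bond, and it lets C9 be copied from C7. Internal delivery from the C7 oxygen (via 25) gives the α alcohol, whereas an external hydride would approach anti to C14 and give the epimer. The precursor has one stereocentre fewer.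

Ketone 24 is traced to its C8 epimer 22 and, by re-forming the C8–C14 bond, to cyclopropyl ketone 20 (forward: reductive cleavage through enolate 21). Direct construction of the quaternary methyl, by conjugate addition to a tetrasubstituted enone or by alkylation at a ring-fusion carbon, is the less reliable neighbour of this cut. A cyclopropane fixes the face of the methyl when it is formed. The price is that C8 leaves the cleavage as an enolate. The forward sequence must break the exocyclic and not the ring-fusion bond, then bring C8 to the trans configuration (through dienolate 23) without losing the C1=C2 olefin.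

An oxidation-state change leads from 20 to cyclopropyl diol 19, and the key disconnection removes C14 (the C14–C4 and C14–C8 bonds) to give dienediol 17. Compound 17 is flat at both ring-fusion carbons and has only two stereocentres, both carbinols on the β face. Compared with a variant that keeps a silyl ether on C9, the free cis diol is preferred: both oxygens direct to the same face and nothing bulky sits where the methylene must arrive. The forward reaction must deliver CH2 to the tetrasubstituted olefin from the β face (via zinc alkoxide 18) and spare C1=C2.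

The C7–isopropyl bond of 17 is cut next, through silyl ether 16 to enone 13 and isopropylmagnesium chloride 14 (used as cerium reagent 15). In 13 the only stereocentre is C9, and its silyloxy group is the one element that can tell the faces of the C7 carbonyl apart. A nucleophile should enter anti to it, so the C7 hydroxyl comes out cis to the C9 oxygen. C9 is therefore carried as the β epimer, opposite to the target, which costs nothing because C9 is oxidized later.

Enone 13 is opened at C4–C5 (retro-Nazarov) to divinyl ketone 12, and this at C7–C8, through alcohol 11, to vinyllithium 10 (from bromide 8) and acrolein 9. Other cyclopentenone annulations onto a cycloalkenyl halide put the carbonyl at C6 or need a functional group on C4. The electrocyclization bonds the unfunctionalized vinylic C4 and leaves the olefin at C4=C8, where the key step needs it. The forward cyclization must tolerate the allylic silyl ether and the skipped diene.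

Silyl ether 8 comes from alcohol 7, and 7 from bromodienone 6 by disconnecting the C9–H bond. An α-bromo enone is a good substrate for catalytic enantioselective reduction, and the bromine is also the handle for the C7–C8 bond. This is the only step where a reagent introduces absolute configuration.

The seven-membered ring of 6 is contracted by removing C8, giving dibromocyclopropane 5, made from diene 2 and bromoform 3 (as carbene 4), and 2 comes from 3-methylanisole 1. The arene supplies six ring carbons with the methyl group and, after reduction, the C1=C2 olefin and an enol ether that steers the carbene. The forward ring expansion must stop at the dienone.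

## Roads not taken

Alternative 1: The cut is at C8–C9 and C3–C4 by an enone–olefin [2+2] photocycloaddition, followed by oxidative cleavage of the C3–C9 glycol bond (a de Mayo-type two-carbon ring expansion). Irradiation of 3-methylcyclopent-2-en-1-one A1 with 4-methyl-1,2-bis(trimethylsilyloxy)cyclopent-1-ene A2 would give the cis-anti-cis tricycle A3, and desilylation with glycol cleavage would open it to the cis-fused triketone A4.
- Merits: two simple five-membered rings deliver the quaternary C4 and the whole skeleton except the isopropyl group in two or three operations. The olefin partner is symmetric about its double bond, so there is no regiochemical question.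
- Where it is better: in A4, C8 lies between two carbonyls, so the trans ring fusion can be reached by equilibration before any tertiary alcohol or β,γ-olefin exists. The chosen plan must correct C8 next to a finished carbinol (step 14).
- Weak points: A3 is racemic with no obvious handle for absolute control. C1 arrives saturated and C3 as a ketone, so the C1=C2 olefin needs dehydrogenation toward C2 and removal of the C3 oxygen. Three ketones (C3, C7, C9) must be told apart before isopropyl addition and C9 reduction.
- Against it the chosen plan sets enantiocontrol from one catalytic reduction, the C1=C2 olefin present from step 1, and never more than one carbonyl in the molecule.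

Alternative 2: The cut is at C4–C5 by a Nazarov cyclization onto a seven-membered ring that already carries the C4 methyl. Cu(OTf)2 A6 with a chiral bisoxazoline ligand would chelate the C7 and C9 carbonyls of the β-silyl dienone A5; conrotatory closure forms C4–C5 and the quaternary centre, and loss of silicon places the olefin at C5=C6 in diketone A7.
- Merits: ring, quaternary stereocentre and absolute configuration come from one catalytic step, with no temporary ring. It is the same reaction class as step 8 of the chosen route but does far more.
- Where it is better: C8 again sits between two carbonyls, so the ring fusion is easier than in the chosen plan.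
- Weak points: the bonding terminus is fully substituted, and such closures are slow. Torquoselective two-point catalysis is established mainly for less substituted termini. A5 is a cross-conjugated tricarbonyl-type cycloheptadienone with the same labile β,γ-olefin. Downstream, the isopropyl group must be added to one carbonyl of an enolizable 1,3-diketone and the C5=C6 olefin reduced.
- If the cyclization were selective, this road would be shorter. The chosen plan sets against it that every step is precedented on its substrate class and that the stereocentres are set one at a time.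

Alternative 3: The cut is at C1–C10 and C3–C4, a formal [4+3] annulation. Rh2(S-DOSP)4 A8 would decompose methyl 2-diazobut-3-enoate A9; the vinylcarbenoid cyclopropanates the terminal silyl enol ether of diene A10, and Cope rearrangement of the cis-divinylcyclopropane gives cycloheptadiene A11.
- Merits: the route is convergent, and the seven-membered ring, the quaternary C4 and both olefins are formed in one step with catalyst control. The C1=C2 olefin is conjugated to the ester and cannot wander.
- Where it is better: C7 is still a ketal, so the isopropyl carbinol would be made after the C8 hydrogen is in place, which is the more natural order. In this respect it is clearly ahead of the chosen plan.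
- Weak points: the unsubstituted vinyldiazoacetate A9 is labile and less well behaved in enantioselective carbenoid chemistry than substituted ones. The Cope step must create a quaternary centre at a tetrasubstituted olefin terminus. The C1 ester has to be reduced to a methyl over several steps without moving the olefin. C8 is again fixed by protonation of an enol derivative.
- The chosen plan sets against it cheap achiral feedstocks, no diazo compound, the methyl group present from the start and a robust source of chirality.

Key step: step 11

Remarks on the chemistry: atom numbers C1–C14 and the face labels α/β are those defined above. The isopropyl nucleophile is assumed to add to enone 13 anti to the pseudoaxial C9 silyloxy group, so C9 is carried as the β epimer until it is oxidized in step 12.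

## Route

Step 1
Reactants: 1 3-methylanisole
Product: 2 1-methoxy-5-methylcyclohexa-1,4-diene
Conditions: Li, liquid NH3, THF, t-BuOH, −78 to −33 °C; H2O work-up
Reagents that add atoms: none
Why: Birch reduction; the two donor substituents end on the remaining double bonds, so the 2,5-dihydro isomer with the enol ether and the isolated trisubstituted olefin (future C1=C2) forms, and neutral work-up keeps the enol ether.

Step 2
Reactants: 2 1-methoxy-5-methylcyclohexa-1,4-diene; 3 bromoform
Product: 5 racemic 7,7-dibromo-1-methoxy-3-methylbicyclo[4.1.0]hept-3-ene, via dibromocarbene 4 (not isolated)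
Conditions: KOt-Bu, pentane, −20 to 0 °C
Reagents that add atoms: none
Why: α-Elimination gives electrophilic dibromocarbene, which adds in a [2+1] cycloaddition to the more electron-rich enol ether double bond rather than to the alkyl-substituted one; the cyclopropane is necessarily cis-fused.

Step 3
Reactants: 5 racemic 7,7-dibromo-1-methoxy-3-methylbicyclo[4.1.0]hept-3-ene
Product: 6 2-bromo-6-methylcyclohepta-2,5-dien-1-one
Conditions: AgNO3 (1.2 equiv), CaCO3, acetone–H2O, 0 °C, dark; crude product used at once
Reagents that add atoms: water, O
Why: Silver-assisted ionization of one C–Br bond is concerted with disrotatory opening of the cyclopropane (cyclopropyl-to-allyl cation ring expansion), the cation being stabilized by the methoxy group, and water converts the oxocarbenium ion into the 2-bromo enone (C9 carbonyl, C8 bromide, C4=C8). Buffered, cold conditions and immediate use limit loss of HBr toward a tropone.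

Step 4
Reactants: 6 2-bromo-6-methylcyclohepta-2,5-dien-1-one
Product: 7 (1R)-2-bromo-6-methylcyclohepta-2,5-dien-1-ol
Conditions: (S)-2-methyl-CBS-oxazaborolidine (0.2 equiv), catecholborane (1.5 equiv), toluene, −78 °C
Reagents that add atoms: none
Why: Corey–Bakshi–Shibata reduction; the ketone binds the catalyst with the α-bromovinyl flank as the large group, so hydride from the coordinated borane should give the (R)-alcohol, and catecholborane at −78 °C leaves both olefins alone. This is the only reagent-controlled stereocentre of the route.

Step 5
Reactants: 7 (1R)-2-bromo-6-methylcyclohepta-2,5-dien-1-ol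
Product: 8 {[(1R)-2-bromo-6-methylcyclohepta-2,5-dien-1-yl]oxy}tri(propan-2-yl)silane
Conditions: triisopropylsilyl triflate, 2,6-lutidine, CH2Cl2, 0 °C
Reagents that add atoms: triisopropylsilyl trifluoromethanesulfonate, CC(C)[Si](OS(=O)(=O)C(F)(F)F)(C(C)C)C(C)C
Why: O-Silylation with a silyl triflate; the bulky, acid-tolerant triisopropylsilyl group is chosen to survive the Lewis acid of step 8 and to shield one face in step 9.

Step 6
Reactants: 8 {[(1R)-2-bromo-6-methylcyclohepta-2,5-dien-1-yl]oxy}tri(propan-2-yl)silane; 9 acrolein
Product: 11 1-[(7R)-5-methyl-7-{[tri(propan-2-yl)silyl]oxy}cyclohepta-1,4-dien-1-yl]prop-2-en-1-ol (both carbinol epimers), via vinyllithium 10 (not isolated)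
Conditions: t-BuLi (2.1 equiv), THF, −78 °C; then 9, −78 °C; aq. NH4Cl
Reagents that add atoms: none
Why: Bromine–lithium exchange at −78 °C outpaces deprotonation and retro-Brook silyl migration, and 1,2-addition of the vinyllithium to the aldehyde forms the C7–C8 bond; the new carbinol centre is oxidized away in step 7.

Step 7
Reactants: 11 1-[(7R)-5-methyl-7-{[tri(propan-2-yl)silyl]oxy}cyclohepta-1,4-dien-1-yl]prop-2-en-1-ol
Product: 12 1-[(7R)-5-methyl-7-{[tri(propan-2-yl)silyl]oxy}cyclohepta-1,4-dien-1-yl]prop-2-en-1-one
Conditions: MnO2 (excess), CH2Cl2, 0 to 25 °C; filtration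
Reagents that add atoms: none
Why: MnO2 oxidizes the doubly allylic alcohol under neutral conditions and is removed by filtration, so the polymerizable vinyl ketone sees neither base nor aqueous work-up.

Step 8
Reactants: 12 1-[(7R)-5-methyl-7-{[tri(propan-2-yl)silyl]oxy}cyclohepta-1,4-dien-1-yl]prop-2-en-1-one
Product: 13 (8R)-6-methyl-8-{[tri(propan-2-yl)silyl]oxy}-3,4,7,8-tetrahydroazulen-1(2H)-one
Conditions: SnCl4 (1.1 equiv), CH2Cl2, −78 to −20 °C; aq. NaHCO3
Reagents that add atoms: none
Why: Nazarov cyclization; the Lewis-acid complex of the cross-conjugated dienone closes by 4π conrotatory electrocyclization to form C4–C5, and proton loss at C4 from the oxyallyl cation gives the more substituted C4=C8 enone. The ring substituent α to the carbonyl favours the reactive conformer, and the transient C4 stereocentre is erased.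

Step 9
Reactants: 13 (8R)-6-methyl-8-{[tri(propan-2-yl)silyl]oxy}-3,4,7,8-tetrahydroazulen-1(2H)-one; 14 isopropylmagnesium chloride
Product: 16 (1R,8R)-6-methyl-1-(propan-2-yl)-8-{[tri(propan-2-yl)silyl]oxy}-1,2,3,4,7,8-hexahydroazulen-1-ol, via isopropylcerium dichloride 15 (not isolated)
Conditions: CeCl3 (anhydrous), THF, 14, −78 °C; then 13, −78 to −40 °C; aq. NH4Cl
Reagents that add atoms: none
Why: Organocerium 1,2-addition avoids enolization at C6, γ-deprotonation at C3 and conjugate addition. The C9 silyloxy group sits pseudoaxially on the β face to escape allylic 1,3-strain with the C7 carbonyl, so the isopropyl group should enter from the α face and leave the C7 hydroxyl β, cis to the C9 oxygen (1,3-induction).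

Step 10
Reactants: 16 (1R,8R)-6-methyl-1-(propan-2-yl)-8-{[tri(propan-2-yl)silyl]oxy}-1,2,3,4,7,8-hexahydroazulen-1-ol
Product: 17 (1R,8R)-6-methyl-1-(propan-2-yl)-1,2,3,4,7,8-hexahydroazulene-1,8-diol
Conditions: tetrabutylammonium fluoride, THF, 0 to 25 °C
Reagents that add atoms: none
Why: Fluoride-mediated desilylation; it frees the second β hydroxyl so that both hydroxyls can direct the carbenoid and no bulky group blocks the β face at C8.

Step 11
Reactants: 17 (1R,8R)-6-methyl-1-(propan-2-yl)-1,2,3,4,7,8-hexahydroazulene-1,8-diol
Product: 19 6-methyl-1-(propan-2-yl)-1,2,3,4,7,8-hexahydro-3a,8a-methanoazulene-1,8-diol (carbinol centres as in 17; methano bridge on the face of both hydroxyls), via bis(ethylzinc) alkoxide 18 (not isolated)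
Conditions: Et2Zn (5 equiv), CH2Cl2, −20 °C; then CH2I2 (5 equiv), −20 to 0 °C; aq. NH4Cl
Reagents that add atoms: diiodomethane, ICI
Why: Et2Zn first converts both hydroxyls into ethylzinc alkoxides 18 and, with CH2I2, forms the carbenoid EtZnCH2I (Furukawa variant of the Simmons–Smith reaction). The carbenoid is held by the alkoxide oxygens and transfers its methylene to the adjacent C4=C8 olefin through the butterfly-type transition state, so that C14–C4 and C14–C8 form in one concerted, stereospecific [2+1] step; the three-membered ring closes by syn addition without an open-chain intermediate. The closest known reaction type is the hydroxyl-directed cyclopropanation of cyclic allylic alcohols, including tetrasubstituted ring-fusion olefins used as latent angular methyl groups. Both new stereocentres, C4 and C8, are set by the face of delivery, and the tertiary C7 alkoxide and the secondary C9 alkoxide, both β, direct to the same face; cis fusion of the cyclopropane is geometrically enforced. The step needs face selectivity (β) and site selectivity (C4=C8 over C1=C2). The first is secured by the two syn alkoxides; the second by the higher nucleophilicity of the tetrasubstituted olefin and its allylic relation to both alkoxides, whereas C1=C2 is only homoallylic to the C9 alkoxide and is further held back by limiting carbenoid and temperature. The β methylene becomes the C14 methyl of the target in step 13.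

Step 12
Reactants: 19 6-methyl-1-(propan-2-yl)-1,2,3,4,7,8-hexahydro-3a,8a-methanoazulene-1,8-diol
Product: 20 1-hydroxy-6-methyl-1-(propan-2-yl)-1,2,3,4-tetrahydro-3a,8a-methanoazulen-8(7H)-one (hydroxyl and methano bridge cis)
Conditions: Dess–Martin periodinane, pyridine, CH2Cl2, 0 °C
Reagents that add atoms: none
Why: Dess–Martin oxidation of the secondary cyclopropylcarbinol; the tertiary hydroxyl cannot be oxidized, pyridine buffering avoids cyclopropylcarbinyl ionization and olefin migration, and retro-aldol cleavage is blocked because it would need an enolate on the cyclopropane.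

Step 13
Reactants: 20 1-hydroxy-6-methyl-1-(propan-2-yl)-1,2,3,4-tetrahydro-3a,8a-methanoazulen-8(7H)-one
Product: 22 (3R,3aS,8aR)-3-hydroxy-6,8a-dimethyl-3-(propan-2-yl)-2,3,3a,5,8,8a-hexahydroazulen-4(1H)-one (cis-fused), via dilithium alkoxide enolate 21 (not isolated)
Conditions: Li (2.5 equiv), liquid NH3–THF, −78 °C, ketone added to the metal solution; isoprene; solid NH4Cl
Reagents that add atoms: none
Why: Dissolving-metal reductive cleavage of a cyclopropyl ketone; the ketyl radical anion breaks the cyclopropane bond that overlaps best with the carbonyl π system, the exocyclic C8–C14 bond and not the ring-fusion C4–C8 bond, so C14 becomes the β methyl on C4 and C8 a tetrasubstituted enolate. Kinetic protonation on work-up should occur anti to the isopropyl group and give mainly the cis-fused C8 epimer, which step 14 corrects.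

Step 14
Reactants: 22 (3R,3aS,8aR)-3-hydroxy-6,8a-dimethyl-3-(propan-2-yl)-2,3,3a,5,8,8a-hexahydroazulen-4(1H)-one
Product: 24 (3R,3aR,8aR)-3-hydroxy-6,8a-dimethyl-3-(propan-2-yl)-2,3,3a,5,8,8a-hexahydroazulen-4(1H)-one (trans-fused), via potassium dienolate 23 (not isolated)
Conditions: KOt-Bu (3 equiv), t-BuOH–THF, 25 °C; then inverse quench into 10% aq. AcOH, 0 °C
Reagents that add atoms: none
Why: Base-mediated α-epimerization under thermodynamic control; reversible enolization toward C8 lets C9 move to the β face, trans to the isopropyl group and hydrogen-bonded to the C7 hydroxyl (trans ring fusion). In t-BuOH the ketone rests mainly as the extended dienolate, which cannot undergo retro-aldol cleavage, and kinetic α-protonation at C10 on the acidic quench (deconjugative protonation) returns the C1=C2 olefin.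

Step 15
Reactants: 24 (3R,3aR,8aR)-3-hydroxy-6,8a-dimethyl-3-(propan-2-yl)-2,3,3a,5,8,8a-hexahydroazulen-4(1H)-one
Product: 26 (3R,3aS,4S,8aR)-6,8a-dimethyl-3-(propan-2-yl)-1,2,3,3a,4,5,8,8a-octahydroazulene-3,4-diol, via alkoxydiacetoxyborohydride 25 (not isolated)
Conditions: tetramethylammonium triacetoxyborohydride (5 equiv), MeCN–AcOH, −25 °C
Reagents that add atoms: none
Why: Evans–Saksena hydroxyl-directed reduction; acetate exchange binds boron to the C7 hydroxyl, and hydride is delivered intramolecularly to the β face of the C9 carbonyl, giving the α (1,3-anti) alcohol. Only the trans-fused ketone can deliver internally, and the mildly acidic medium leaves the β,γ-olefin in place.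

Step 16
Reactants: 26 (3R,3aS,4S,8aR)-6,8a-dimethyl-3-(propan-2-yl)-1,2,3,3a,4,5,8,8a-octahydroazulene-3,4-diol; 27 2-acetoxybenzoyl chloride
Product: 29 (3R,3aS,4S,8aR)-3-hydroxy-6,8a-dimethyl-3-(propan-2-yl)-1,2,3,3a,4,5,8,8a-octahydroazulen-4-yl 2-hydroxybenzoate, via acetylsalicylate ester 28 (not isolated)
Conditions: pyridine, 4-(dimethylamino)pyridine (cat.), CH2Cl2, 0 to 25 °C; then pyrrolidine, 0 °C
Reagents that add atoms: none
Why: Acylation of the secondary hydroxyl with an acid chloride under nucleophilic catalysis (the tertiary hydroxyl is inert), then selective aminolysis of the phenolic acetate, which is far more reactive than the hindered, hydrogen-bonded salicylate ester.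

## Compound list

1 | 3-methylanisole | COc1cccc(C)c1 | starting material
2 | 1-methoxy-5-methylcyclohexa-1,4-diene | COC1=CCC=C(C)C1 | intermediate
3 | bromoform | BrC(Br)Br | starting material
4 | dibromocarbene | Br[C]Br | intermediate (not isolated)
5 | racemic 7,7-dibromo-1-methoxy-3-methylbicyclo[4.1.0]hept-3-ene (cis-fused) | COC12CC(C)=CCC1C2(Br)Br | intermediate
6 | 2-bromo-6-methylcyclohepta-2,5-dien-1-one | O=C1C(Br)=CCC=C(C)C1 | intermediate
7 | (1R)-2-bromo-6-methylcyclohepta-2,5-dien-1-ol | O[C@H]1C(Br)=CCC=C(C)C1 | intermediate
8 | {[(1R)-2-bromo-6-methylcyclohepta-2,5-dien-1-yl]oxy}tri(propan-2-yl)silane | CC(C)[Si](O[C@H]1C(Br)=CCC=C(C)C1)(C(C)C)C(C)C | intermediate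
9 | acrolein | C=CC=O | starting material
10 | [(7R)-5-methyl-7-{[tri(propan-2-yl)silyl]oxy}cyclohepta-1,4-dien-1-yl]lithium | CC(C)[Si](O[C@H]1C([Li])=CCC=C(C)C1)(C(C)C)C(C)C | intermediate (not isolated)
11 | 1-[(7R)-5-methyl-7-{[tri(propan-2-yl)silyl]oxy}cyclohepta-1,4-dien-1-yl]prop-2-en-1-ol (both carbinol epimers) | C=CC(O)C1=CCC=C(C)C[C@H]1O[Si](C(C)C)(C(C)C)C(C)C | intermediate
12 | 1-[(7R)-5-methyl-7-{[tri(propan-2-yl)silyl]oxy}cyclohepta-1,4-dien-1-yl]prop-2-en-1-one | C=CC(=O)C1=CCC=C(C)C[C@H]1O[Si](C(C)C)(C(C)C)C(C)C | intermediate
13 | (8R)-6-methyl-8-{[tri(propan-2-yl)silyl]oxy}-3,4,7,8-tetrahydroazulen-1(2H)-one (C7 ketone, C4=C8, C9 silyloxy β) | CC1=CCC=2CCC(=O)C=2[C@H](O[Si](C(C)C)(C(C)C)C(C)C)C1 | intermediate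
14 | isopropylmagnesium chloride | CC(C)[Mg]Cl | starting material
15 | isopropylcerium dichloride | CC(C)[Ce](Cl)Cl | intermediate (not isolated)
16 | (1R,8R)-6-methyl-1-(propan-2-yl)-8-{[tri(propan-2-yl)silyl]oxy}-1,2,3,4,7,8-hexahydroazulen-1-ol (C7 hydroxyl β, isopropyl α, C9 silyloxy β) | CC1=CCC=2CC[C@@](O)(C(C)C)C=2[C@H](O[Si](C(C)C)(C(C)C)C(C)C)C1 | intermediate
17 | (1R,8R)-6-methyl-1-(propan-2-yl)-1,2,3,4,7,8-hexahydroazulene-1,8-diol (both hydroxyls β; key-step precursor) | CC1=CCC=2CC[C@@](O)(C(C)C)C=2[C@H](O)C1 | intermediate
18 | bis(ethylzinc) alkoxide of 17 | CC1=CCC=2CC[C@@](O[Zn]CC)(C(C)C)C=2[C@H](O[Zn]CC)C1 | intermediate (not isolated)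
19 | 6-methyl-1-(propan-2-yl)-1,2,3,4,7,8-hexahydro-3a,8a-methanoazulene-1,8-diol (cyclopropane across C4–C8, methylene and both hydroxyls β; key-step product) | CC1=CC[C@@]23CC[C@@](O)(C(C)C)[C@@]2(C3)[C@H](O)C1 | intermediate
20 | 1-hydroxy-6-methyl-1-(propan-2-yl)-1,2,3,4-tetrahydro-3a,8a-methanoazulen-8(7H)-one (C9 ketone; hydroxyl and methylene β) | CC1=CC[C@@]23CC[C@@](O)(C(C)C)[C@@]2(C3)C(=O)C1 | intermediate
21 | dilithium salt: C7 lithium alkoxide and C8=C9 lithium enolate, C14 methyl β on C4 | CC1=CC[C@@]2(C)CC[C@@](O[Li])(C(C)C)C2=C(O[Li])C1 | intermediate (not isolated)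
22 | (3R,3aS,8aR)-3-hydroxy-6,8a-dimethyl-3-(propan-2-yl)-2,3,3a,5,8,8a-hexahydroazulen-4(1H)-one (cis-fused, C8–H β) | CC1=CC[C@@]2(C)CC[C@@](O)(C(C)C)[C@H]2C(=O)C1 | intermediate
23 | potassium dienolate of 24 (C9–OK, C9=C10, C1=C2; C8–H α) | CC1=CC[C@@]2(C)CC[C@@](O)(C(C)C)[C@@H]2C(O[K])=C1 | intermediate (not isolated)
24 | (3R,3aR,8aR)-3-hydroxy-6,8a-dimethyl-3-(propan-2-yl)-2,3,3a,5,8,8a-hexahydroazulen-4(1H)-one (trans-fused, C8–H α) | CC1=CC[C@@]2(C)CC[C@@](O)(C(C)C)[C@@H]2C(=O)C1 | intermediate
25 | tetramethylammonium C7-alkoxy(diacetoxy)borohydride of 24 | CC1=CC[C@@]2(C)CC[C@@](O[BH-](OC(C)=O)OC(C)=O)(C(C)C)[C@@H]2C(=O)C1.C[N+](C)(C)C | intermediate (not isolated)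
26 | (3R,3aS,4S,8aR)-6,8a-dimethyl-3-(propan-2-yl)-1,2,3,3a,4,5,8,8a-octahydroazulene-3,4-diol | CC1=CC[C@@]2(C)CC[C@@](O)(C(C)C)[C@@H]2[C@@H](O)C1 | intermediate
27 | 2-acetoxybenzoyl chloride | CC(=O)Oc1ccccc1C(Cl)=O | starting material
28 | (3R,3aS,4S,8aR)-3-hydroxy-6,8a-dimethyl-3-(propan-2-yl)-1,2,3,3a,4,5,8,8a-octahydroazulen-4-yl 2-acetoxybenzoate | CC1=CC[C@@]2(C)CC[C@@](O)(C(C)C)[C@@H]2[C@@H](OC(=O)c2ccccc2OC(C)=O)C1 | intermediate (not isolated)
29 | (3R,3aS,4S,8aR)-3-hydroxy-6,8a-dimethyl-3-(propan-2-yl)-1,2,3,3a,4,5,8,8a-octahydroazulen-4-yl 2-hydroxybenzoate | CC1=CC[C@@]2(C)CC[C@@](O)(C(C)C)[C@@H]2[C@@H](OC(=O)c2ccccc2O)C1 | target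

## Step count and least certain steps

Total step count: 16. Longest linear sequence: 16 steps (from 1).

Step 11 (key step). Most likely failure: methylene transfer also to the C1=C2 olefin, directed by the homoallylic C9 alkoxide, or ionization of the tertiary allylic alkoxide (or of the cyclopropylcarbinyl product) by the zinc iodide that accumulates. Fallback, from 17 back to 19: the samarium carbenoid generated from Sm metal, HgCl2 (cat.) and CH2ICl in THF at −78 °C. It cyclopropanates only olefins carrying an allylic hydroxyl, leaves isolated olefins untouched and produces no strong Lewis acid. No new compound is formed.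

Step 14. This is the weakest point of the plan. Most likely failures: retro-aldol opening of the C7–C8 bond from the potassium alkoxide of the ketone form, incomplete epimerization at the hindered C8–H, or γ-protonation of the dienolate giving the conjugated enone. Fallback, from 22 back to 24, separates the two tasks. DBU in toluene at 80 °C (no alkoxide base) equilibrates both C8 and the olefin to the trans-fused conjugated enone (3R,3aR,8aS)-3-hydroxy-6,8a-dimethyl-3-(propan-2-yl)-2,3,3a,7,8,8a-hexahydroazulen-4(1H)-one F1. Trimethylsilyl triflate and triethylamine convert F1 into the bis(trimethylsilyl) dienol ether F2, which also caps the C7 hydroxyl. Fluoride buffered with AcOH at −78 °C then protonates C10 kinetically and removes both silyl groups to give 24.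

Step 9. Most likely failure: poor or reversed facial selectivity of the 1,2-addition, because 1,3-induction from a single allylic silyloxy group across an sp2 carbon is not assured. Fallback, from 6 back to 20, inverts the temporary centre and keeps its silyl ether through the cyclopropanation.
- The antipodal catalyst in step 4 gives (1S)-2-bromo-6-methylcyclohepta-2,5-dien-1-ol F3.
- Steps 5–8 then give its silyl ether F4, the vinyllithium F5, the dienol F6, the divinyl ketone F7 and the enantiomeric enone F8.
- Syn addition of 15 to F8 gives the tertiary alcohol F9, which has the required C7 configuration and its C9 silyl ether on the α face.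
- The C7 hydroxyl alone directs the cyclopropanation on the unhindered β face to cyclopropane F10.
- Desilylation gives the C9-epimeric cyclopropyl diol F11, and oxidation as in step 12 gives 20.

Step 8. Most likely failure: polymerization of the unsubstituted vinyl ketone or Lewis-acid loss of the silyloxy group before the electrocyclization. Fallback, from 8 (through 10) back to 13, is the silicon-directed Nazarov cyclization. Vinyllithium 10 is added to (E)-3-(trimethylsilyl)prop-2-enal to give the β-silyl dienol F12, and MnO2 gives the β-silyl divinyl ketone F13. FeCl3 in CH2Cl2 at −30 °C cyclizes F13, with the cation stabilized β to silicon, to the cis-fused C5=C6 cyclopentenone F14. RhCl3·3H2O in ethanol then moves the olefin into the C4=C8 position to give 13.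

Step 3. Most likely failure: loss of HBr from the 2-bromo dienone with aromatization to a tropone, or migration of the skipped olefins, during ring opening or isolation. Fallback, from 5 back to 7: the crude ring-opening solution is reduced at once with NaBH4 and CeCl3·7H2O in methanol at −78 °C (Luche reduction) to the stable racemic alcohol F15. A lipase with vinyl acetate is expected to acylate the (R)-enantiomer, giving the (R)-acetate F16, and K2CO3 in methanol releases 7. The dienone is never isolated and step 4 is not needed.

## Further compounds

F0 | step 11 | none | none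
F1 | step 14 | (3R,3aR,8aS)-3-hydroxy-6,8a-dimethyl-3-(propan-2-yl)-2,3,3a,7,8,8a-hexahydroazulen-4(1H)-one (trans-fused conjugated enone) | CC1=CC(=O)[C@H]2[C@](O)(C(C)C)CC[C@]2(C)CC1
F2 | step 14 | bis(trimethylsilyl) dienol ether of 24 (C7–OSiMe3; C9(OSiMe3)=C10, C1=C2) | CC1=CC[C@@]2(C)CC[C@@](O[Si](C)(C)C)(C(C)C)[C@@H]2C(O[Si](C)(C)C)=C1
F3 | step 9 | (1S)-2-bromo-6-methylcyclohepta-2,5-dien-1-ol | O[C@@H]1C(Br)=CCC=C(C)C1
F4 | step 9 | {[(1S)-2-bromo-6-methylcyclohepta-2,5-dien-1-yl]oxy}tri(propan-2-yl)silane | CC(C)[Si](O[C@@H]1C(Br)=CCC=C(C)C1)(C(C)C)C(C)C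
F5 | step 9 | [(7S)-5-methyl-7-{[tri(propan-2-yl)silyl]oxy}cyclohepta-1,4-dien-1-yl]lithium | CC(C)[Si](O[C@@H]1C([Li])=CCC=C(C)C1)(C(C)C)C(C)C
F6 | step 9 | 1-[(7S)-5-methyl-7-{[tri(propan-2-yl)silyl]oxy}cyclohepta-1,4-dien-1-yl]prop-2-en-1-ol | C=CC(O)C1=CCC=C(C)C[C@@H]1O[Si](C(C)C)(C(C)C)C(C)C
F7 | step 9 | 1-[(7S)-5-methyl-7-{[tri(propan-2-yl)silyl]oxy}cyclohepta-1,4-dien-1-yl]prop-2-en-1-one | C=CC(=O)C1=CCC=C(C)C[C@@H]1O[Si](C(C)C)(C(C)C)C(C)C
F8 | step 9 | (8S)-6-methyl-8-{[tri(propan-2-yl)silyl]oxy}-3,4,7,8-tetrahydroazulen-1(2H)-one | CC1=CCC=2CCC(=O)C=2[C@@H](O[Si](C(C)C)(C(C)C)C(C)C)C1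
F9 | step 9 | (1R,8S)-6-methyl-1-(propan-2-yl)-8-{[tri(propan-2-yl)silyl]oxy}-1,2,3,4,7,8-hexahydroazulen-1-ol (hydroxyl β, silyloxy α) | CC1=CCC=2CC[C@@](O)(C(C)C)C=2[C@@H](O[Si](C(C)C)(C(C)C)C(C)C)C1
F10 | step 9 | cyclopropane of F9 (methylene cis to the C7 hydroxyl, C9 silyloxy α) | CC1=CC[C@@]23CC[C@@](O)(C(C)C)[C@@]2(C3)[C@@H](O[Si](C(C)C)(C(C)C)C(C)C)C1
F11 | step 9 | C9 epimer of 19 (C9 hydroxyl α) | CC1=CC[C@@]23CC[C@@](O)(C(C)C)[C@@]2(C3)[C@@H](O)C1
F12 | step 8 | (2E)-1-[(7R)-5-methyl-7-{[tri(propan-2-yl)silyl]oxy}cyclohepta-1,4-dien-1-yl]-3-(trimethylsilyl)prop-2-en-1-ol | C[Si](C)(C)/C=C/C(O)C1=CCC=C(C)C[C@H]1O[Si](C(C)C)(C(C)C)C(C)C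
F13 | step 8 | (2E)-1-[(7R)-5-methyl-7-{[tri(propan-2-yl)silyl]oxy}cyclohepta-1,4-dien-1-yl]-3-(trimethylsilyl)prop-2-en-1-one | C[Si](C)(C)/C=C/C(=O)C1=CCC=C(C)C[C@H]1O[Si](C(C)C)(C(C)C)C(C)C
F14 | step 8 | (8R)-6-methyl-8-{[tri(propan-2-yl)silyl]oxy}-3a,4,8,8a-tetrahydroazulen-1(7H)-one (cis-fused, C5=C6 enone) | CC1=CCC2C=CC(=O)C2[C@H](O[Si](C(C)C)(C(C)C)C(C)C)C1
F15 | step 3 | racemic 2-bromo-6-methylcyclohepta-2,5-dien-1-ol | OC1C(Br)=CCC=C(C)C1
F16 | step 3 | (1R)-2-bromo-6-methylcyclohepta-2,5-dien-1-yl acetate | CC(=O)O[C@H]1C(Br)=CCC=C(C)C1
A1 | alternative 1 | 3-methylcyclopent-2-en-1-one | CC1=CC(=O)CC1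
A2 | alternative 1 | 4-methyl-1,2-bis(trimethylsilyloxy)cyclopent-1-ene | CC1CC(O[Si](C)(C)C)=C(O[Si](C)(C)C)C1
A3 | alternative 1 | cis-anti-cis tricyclo[5.3.0.0(2,6)]decanone bis(trimethylsilyl) ether (photoadduct) | C[C@@H]1C[C@]2(O[Si](C)(C)C)[C@@]3(C)CCC(=O)[C@H]3[C@]2(O[Si](C)(C)C)C1
A4 | alternative 1 | cis-fused 3a,6-dimethylperhydroazulene-1,4,8-trione | C[C@@H]1CC(=O)[C@@]2(C)CCC(=O)[C@H]2C(=O)C1
A5 | alternative 2 | 3,6-dimethyl-2-[(2E)-3-(trimethylsilyl)prop-2-enoyl]cyclohepta-2,5-dien-1-one | CC1=CCC(C)=C(C(=O)/C=C/[Si](C)(C)C)C(=O)C1
A6 | alternative 2 | Cu(OTf)2 | [Cu+2].[O-]S(=O)(=O)C(F)(F)F.[O-]S(=O)(=O)C(F)(F)F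
A7 | alternative 2 | trans-fused bicyclic enedione (C7 and C9 ketones, C5=C6, C1=C2, quaternary C4) | CC1=CC[C@@]2(C)C=CC(=O)[C@@H]2C(=O)C1
A8 | alternative 3 | Rh2(S-DOSP)4, dirhodium tetrakis[(S)-N-(4-dodecylbenzenesulfonyl)prolinate] | [Rh+2].[Rh+2].CCCCCCCCCCCCc1ccc(cc1)S(=O)(=O)N1CCC[C@H]1C([O-])=O.CCCCCCCCCCCCc1ccc(cc1)S(=O)(=O)N1CCC[C@H]1C([O-])=O.CCCCCCCCCCCCc1ccc(cc1)S(=O)(=O)N1CCC[C@H]1C([O-])=O.CCCCCCCCCCCCc1ccc(cc1)S(=O)(=O)N1CCC[C@H]1C([O-])=O
A9 | alternative 3 | methyl 2-diazobut-3-enoate | COC(=O)C(=[N+]=[N-])C=C
A10 | alternative 3 | tert-butyldimethyl{[1-(7-methyl-1,4-dioxaspiro[4.4]non-6-en-6-yl)ethenyl]oxy}silane | C=C(O[Si](C)(C)C(C)(C)C)C1=C(C)CCC12OCCO2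
A11 | alternative 3 | bicyclic cyclohepta-1,4-diene (C1 methyl ester, C9 silyl enol ether, C7 ketal, quaternary C4) | COC(=O)C1=CC[C@@]2(C)CCC3(OCCO3)C2=C(O[Si](C)(C)C(C)(C)C)C1
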